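**Strategy.** The carbocycle of the 7,8-dihydro-6H-isochromen-6-one core (C4a, C5, C6, C7, C8, C8a) is cut at C6–C7 and C4a–C8a into two open-chain units, enynal 6 and nitro ketone 10. The key step exploits the tertiary α-ketol (C6=O beside C7–O) and the fact that C4a and C8a are both β-carbons of carbonyl groups, so each new bond joins carbons of like polarity. A nitro group on C8a and a chiral carbene on C6 reverse the polarity: nitro-Michael addition, loss of nitrous acid, alkene shift and crossed benzoin closure in one flask give ketol 15 with C7 set. Gold-catalysed pyran closure, esterification and desilylation finish the synthesis.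

Key step: step 5

Assumption: compounds 1, 2, 7 (as its 60 wt % aqueous solution), 8 and 18 are taken as commercial, and the (5aS,10bR) antipode of the triazolium salt is assumed to deliver the 6S ketol (its mirror image is used if the sense of induction is the opposite).

Step 1
Reactants: 1 (E)-pent-2-en-4-yn-1-ol; 2 (E)-3-(dimethylamino)prop-2-enal
Product: 5 (2E,6E)-8-hydroxyocta-2,6-dien-4-ynal, via dilithium salt 3 (not isolated), via amino alcohol 4 (not isolated)
Conditions: n-BuLi (2.1 equiv), THF, −78 to 0 °C; then 2, 0 °C; aq. HCl work-up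
Reagents that add atoms: water, O
Why: 1,2-addition of the lithium acetylide to the vinylogous formamide and acid-induced loss of dimethylamine (formylvinylation of an organolithium with 3-(dimethylamino)acrolein) should give the E enal, the lithium alkoxide being a spectator.

Step 2
Reactants: 5 (2E,6E)-8-hydroxyocta-2,6-dien-4-ynal
Product: 6 (2E,6E)-8-oxoocta-2,6-dien-4-yn-1-yl acetate
Conditions: Ac2O, pyridine, 4-(dimethylamino)pyridine (cat.), CH2Cl2, 0 °C
Reagents that add atoms: acetic anhydride, CC(=O)OC(C)=O
Why: Nucleophile-catalysed O-acylation (esterification) of the primary allylic alcohol should leave the enal untouched.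

Step 3
Reactants: 7 2,2-dimethoxyacetaldehyde; 8 1-(triphenylphosphoranylidene)propan-2-one
Product: 9 (3E)-5,5-dimethoxypent-3-en-2-one
Conditions: 7 (60 wt % in H2O), 8 (1.1 equiv), CH2Cl2, rt
Reagents that add atoms: none
Why: Wittig olefination of the aldehyde with the stabilised acetonylidene ylide should give the E enone and tolerates the water that accompanies 7.

Step 4
Reactants: 9 (3E)-5,5-dimethoxypent-3-en-2-one
Product: 10 5,5-dimethoxy-4-nitropentan-2-one
Conditions: NaNO2 (2 equiv), AcOH (2 equiv), THF, rt; used without chromatography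
Reagents that add atoms: sodium nitrite, [Na+].[O-]N=O
Why: Conjugate addition of nitrous acid through nitrogen to the enone (hydronitration of an α,β-unsaturated ketone with NaNO2/AcOH) should give the β-nitro ketone with the nitro group on the carbon that bears the acetal, the new centre being racemic and destroyed in step 5.

Step 5
Reactants: 6 (2E,6E)-8-oxoocta-2,6-dien-4-yn-1-yl acetate; 10 5,5-dimethoxy-4-nitropentan-2-one
Product: 15 (6S)-4-(dimethoxymethyl)-6-hydroxy-6-methyl-3-[(3E)-5-acetoxypent-3-en-1-yn-1-yl]cyclohex-2-en-1-one (C4 epimers), via nitronate salt 11 (not isolated), via nitro aldehyde 12 (not isolated), via enone 13 (not isolated), via dienynal 14 (not isolated)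
Conditions: 10 (1.2 equiv), 1,8-diazabicyclo[5.4.0]undec-7-ene (DBU, 1.2 equiv), THF, −20 °C, then 6; then DBU (1.0 equiv), rt; then (5aS,10bR)-2-(pentafluorophenyl)-5a,10b-dihydro-4H,6H-indeno[2,1-b][1,2,4]triazolo[4,3-d][1,4]oxazin-2-ium tetrafluoroborate (15 mol %), rt
Reagents that add atoms: none
Why: DBU converts 10 into nitronate 11, which adds in a Michael sense to the enal β-carbon of 6 (C4a–C8a bond), and the tertiary β-nitro ketone 12 then loses nitrous acid by an E1cB path to enone 13, so that the nitro ketone acts as a β-acylvinyl anion equivalent. The second portion of DBU moves the double bond through the dienolates into conjugation with the formyl and alkynyl groups (14), after which the triazolylidene adds to the formyl carbon and the resulting acyl-anion equivalent attacks the methyl ketone (C6–C7 bond). The closest known reaction types are the nitro-Michael/nitrous acid elimination sequence of β-nitro carbonyl compounds, base-mediated conjugative alkene migration and the carbene-catalysed intramolecular crossed aldehyde–ketone benzoin reaction, here run as a base/carbene relay. The six-membered carbocycle closes by a 6-exo-trig addition to the ketone carbonyl. The new C7 stereocentre is set by the chiral triazolylidene, which selects the face of the ketone, while the labile C8a centre epimerises through the dienolate and is erased in step 6. The step needs 1,4- rather than 1,2- or 1,6-addition to 6 (addition of the hindered nitronate to the formyl group is reversible and the formyl-activated β-carbon is the nearest soft site) and needs the benzoin closure to wait for the alkene shift, which the late addition of the triazolium salt should secure; only the 2E isomer of 14 can close, and E/Z exchange through the dienolate should feed it.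

Step 6
Reactants: 15 (6S)-4-(dimethoxymethyl)-6-hydroxy-6-methyl-3-[(3E)-5-acetoxypent-3-en-1-yn-1-yl]cyclohex-2-en-1-one
Product: 17 (2E)-3-[(7S)-7-hydroxy-7-methyl-6-oxo-7,8-dihydro-6H-isochromen-3-yl]prop-2-en-1-yl acetate, via formyl enone 16 (not isolated)
Conditions: AuCl3 (5 mol %), CF3CO2H, H2O (5 equiv), ClCH2CH2Cl, rt
Reagents that add atoms: water, O
Why: Acid hydrolysis of the acetal gives formyl enone 16, whose enol oxygen should add 6-endo-dig to the gold-activated alkyne (cycloisomerisation of an ortho-alkynyl carbonyl compound) to give the pyran, the C8a stereocentre becoming trigonal.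

Step 7
Reactants: 18 2,4-dihydroxy-6-methylbenzoic acid (orsellinic acid)
Product: 19 tert-butyldimethylsilyl 2,4-bis[(tert-butyldimethylsilyl)oxy]-6-methylbenzoate
Conditions: TBSCl (3.5 equiv), imidazole, DMF, 40 °C
Reagents that add atoms: tert-butyldimethylsilyl chloride, CC(C)(C)[Si](C)(C)Cl
Why: Silylation should convert both phenols into silyl ethers and the acid into its silyl ester.

Step 8
Reactants: 19 tert-butyldimethylsilyl 2,4-bis[(tert-butyldimethylsilyl)oxy]-6-methylbenzoate
Product: 20 2,4-bis[(tert-butyldimethylsilyl)oxy]-6-methylbenzoyl chloride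
Conditions: (COCl)2 (1.2 equiv), N,N-dimethylformamide (cat.), CH2Cl2, 0 °C to rt
Reagents that add atoms: oxalyl chloride, O=C(Cl)C(Cl)=O
Why: Acyl chloride formation from the silyl ester with the chloroiminium salt from oxalyl chloride and DMF runs under neutral conditions and should leave the aryl silyl ethers intact.

Step 9
Reactants: 17 (2E)-3-[(7S)-7-hydroxy-7-methyl-6-oxo-7,8-dihydro-6H-isochromen-3-yl]prop-2-en-1-yl acetate; 20 2,4-bis[(tert-butyldimethylsilyl)oxy]-6-methylbenzoyl chloride
Product: 21 (7S)-3-[(1E)-3-acetoxyprop-1-en-1-yl]-7-methyl-6-oxo-7,8-dihydro-6H-isochromen-7-yl 2,4-bis[(tert-butyldimethylsilyl)oxy]-6-methylbenzoate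
Conditions: 20 (2 equiv), 4-(dimethylamino)pyridine (2 equiv), Et3N, CH2Cl2, rt to 40 °C
Reagents that add atoms: none
Why: Nucleophile-catalysed acyl transfer (esterification) should acylate the only hydroxyl group, the tertiary C7 alcohol, with retention because no bond to C7 is broken.

Step 10
Reactants: 21 (7S)-3-[(1E)-3-acetoxyprop-1-en-1-yl]-7-methyl-6-oxo-7,8-dihydro-6H-isochromen-7-yl 2,4-bis[(tert-butyldimethylsilyl)oxy]-6-methylbenzoate
Product: 22 (7S)-3-[(1E)-3-acetoxyprop-1-en-1-yl]-7-methyl-6-oxo-7,8-dihydro-6H-isochromen-7-yl 2,4-dihydroxy-6-methylbenzoate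
Conditions: HF·pyridine, pyridine, THF, 0 °C
Reagents that add atoms: none
Why: Fluoride-mediated desilylation should cleave the two aryl silyl ethers while the acetate, the aryl ester and the pyranone survive.

**Compound list**

1 | (E)-pent-2-en-4-yn-1-ol | C#C/C=C/CO | starting material
2 | (E)-3-(dimethylamino)prop-2-enal | CN(C)/C=C/C=O | starting material
3 | dilithium salt of 1 (alkoxide and acetylide) | [Li+].[Li+].[C-]#C/C=C/C[O-] | intermediate
4 | (2E,7E)-8-(dimethylamino)octa-2,7-dien-4-yne-1,6-diol (racemic at C6) | OC/C=C/C#CC(O)/C=C/N(C)C | intermediate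
5 | (2E,6E)-8-hydroxyocta-2,6-dien-4-ynal | OC/C=C/C#C/C=C/C=O | intermediate
6 | (2E,6E)-8-oxoocta-2,6-dien-4-yn-1-yl acetate | CC(=O)OC/C=C/C#C/C=C/C=O | intermediate
7 | 2,2-dimethoxyacetaldehyde | COC(OC)C=O | starting material
8 | 1-(triphenylphosphoranylidene)propan-2-one | CC(=O)C=P(c1ccccc1)(c1ccccc1)c1ccccc1 | starting material
9 | (3E)-5,5-dimethoxypent-3-en-2-one | COC(OC)/C=C/C(C)=O | intermediate
10 | 5,5-dimethoxy-4-nitropentan-2-one (racemic) | COC(OC)C(CC(C)=O)[N+](=O)[O-] | intermediate
11 | DBU-H salt of the nitronate of 10 | COC(OC)C(CC(C)=O)=[N+]([O-])[O-].C1CCC2=[NH+]CCCN2CC1 | intermediate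
12 | 4-(dimethoxymethyl)-4-nitro-6-oxo-3-[(3E)-5-acetoxypent-3-en-1-yn-1-yl]heptanal (diastereomers) | COC(OC)C(CC(C)=O)([N+](=O)[O-])C(CC=O)C#C/C=C/COC(C)=O | intermediate
13 | 4-(dimethoxymethyl)-6-oxo-3-[(3E)-5-acetoxypent-3-en-1-yn-1-yl]hept-4-enal (E/Z at C4) | COC(OC)C(=CC(C)=O)C(CC=O)C#C/C=C/COC(C)=O | intermediate
14 | (2E)-4-(dimethoxymethyl)-6-oxo-3-[(3E)-5-acetoxypent-3-en-1-yn-1-yl]hept-2-enal (reactive isomer, formyl cis to C4) | COC(OC)C(CC(C)=O)/C(C#C/C=C/COC(C)=O)=C\C=O | intermediate
15 | (6S)-4-(dimethoxymethyl)-6-hydroxy-6-methyl-3-[(3E)-5-acetoxypent-3-en-1-yn-1-yl]cyclohex-2-en-1-one (C4 epimers) | CC(=O)OC/C=C/C#CC1=CC(=O)[C@@](C)(O)CC1C(OC)OC | intermediate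
16 | (5S)-5-hydroxy-5-methyl-4-oxo-2-[(3E)-5-acetoxypent-3-en-1-yn-1-yl]cyclohex-2-ene-1-carbaldehyde (C1 epimers, enolised) | CC(=O)OC/C=C/C#CC1=CC(=O)[C@@](C)(O)CC1C=O | intermediate
17 | (2E)-3-[(7S)-7-hydroxy-7-methyl-6-oxo-7,8-dihydro-6H-isochromen-3-yl]prop-2-en-1-yl acetate | CC(=O)OC/C=C/C1=CC2=CC(=O)[C@@](C)(O)CC2=CO1 | intermediate
18 | 2,4-dihydroxy-6-methylbenzoic acid | Cc1cc(O)cc(O)c1C(=O)O | starting material
19 | tert-butyldimethylsilyl 2,4-bis[(tert-butyldimethylsilyl)oxy]-6-methylbenzoate | Cc1cc(O[Si](C)(C)C(C)(C)C)cc(O[Si](C)(C)C(C)(C)C)c1C(=O)O[Si](C)(C)C(C)(C)C | intermediate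
20 | 2,4-bis[(tert-butyldimethylsilyl)oxy]-6-methylbenzoyl chloride | Cc1cc(O[Si](C)(C)C(C)(C)C)cc(O[Si](C)(C)C(C)(C)C)c1C(Cl)=O | intermediate
21 | (7S)-3-[(1E)-3-acetoxyprop-1-en-1-yl]-7-methyl-6-oxo-7,8-dihydro-6H-isochromen-7-yl 2,4-bis[(tert-butyldimethylsilyl)oxy]-6-methylbenzoate | CC(=O)OC/C=C/C1=CC2=CC(=O)[C@@](C)(OC(=O)c3c(C)cc(O[Si](C)(C)C(C)(C)C)cc3O[Si](C)(C)C(C)(C)C)CC2=CO1 | intermediate
22 | (7S)-3-[(1E)-3-acetoxyprop-1-en-1-yl]-7-methyl-6-oxo-7,8-dihydro-6H-isochromen-7-yl 2,4-dihydroxy-6-methylbenzoate | CC(=O)OC/C=C/C1=CC2=CC(=O)[C@@](C)(OC(=O)c3c(C)cc(O)cc3O)CC2=CO1 | target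

**Totals.** Total step count: 10. Longest linear sequence: 6 steps (steps 1, 2, 5, 6, 9, 10; the branch through steps 3 and 4 is equally long).

**Steps most likely to fail**

Step 5. Under DBU the enynal may oligomerise or undergo aldol reactions faster than the nitronate adds, and the β-nitro ketone may lose nitrous acid before it adds. The benzoin closure may also begin before the alkene shift is complete and so trap the unconjugated aldehyde, methanol may be lost from the acetal through the dienolate, and the C8a centre may erode the facial selectivity at C7. The fallback sets out from 6 and 10 and returns at 15. The C4a–C8a bond is made first under iminium activation with (S)-α,α-diphenylprolinol trimethylsilyl ether in CH2Cl2, without strong base, and nitro aldehyde 12 is isolated. DBU in a second flask then effects the loss of nitrous acid and the alkene shift to the conjugated aldehyde 14, which is isolated. Finally 14 is closed to 15 with the same triazolium salt and NaOAc in a separate carbene-catalysed crossed benzoin reaction. This fallback makes no new compound (F0).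

Step 6. The oxygen may close 5-exo-dig instead of 6-endo-dig, the alkyne may be hydrated, the acid may ionise the tertiary alcohol and lead to aromatisation, or the allylic acetate may be solvolysed. The fallback sets out from 15 and returns at 17. Pyridinium p-toluenesulfonate in wet acetone unmasks formyl enone 16, which is isolated. Iodine and NaHCO3 in MeCN then close the ring by iodocyclisation to (2E)-3-[(7S)-7-hydroxy-4-iodo-7-methyl-6-oxo-7,8-dihydro-6H-isochromen-3-yl]prop-2-en-1-yl acetate F1. Radical hydrodeiodination (Bu3SnH, Et3B, air, toluene, rt) gives 17.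

Step 9. Acyl transfer from the doubly ortho-substituted acyl chloride to the hindered tertiary hydroxyl may be too slow, so that the acyl chloride decomposes or the base-sensitive pyranone is attacked. The fallback sets out from 18 and 17 and returns at 22. Acid 18 is condensed with acetone (trifluoroacetic anhydride, CF3CO2H) to 7-hydroxy-2,2,5-trimethyl-4H-1,3-benzodioxin-4-one F2. Silylation (TBSCl, imidazole) gives 7-[(tert-butyldimethylsilyl)oxy]-2,2,5-trimethyl-4H-1,3-benzodioxin-4-one F3. The sodium alkoxide of 17 (NaH, THF, 0 °C) opens F3 with loss of acetone to (7S)-3-[(1E)-3-acetoxyprop-1-en-1-yl]-7-methyl-6-oxo-7,8-dihydro-6H-isochromen-7-yl 4-[(tert-butyldimethylsilyl)oxy]-2-hydroxy-6-methylbenzoate F4. HF·pyridine as in step 10 then gives 22.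

Further compounds
F0 | step 5 | none | none
F1 | step 6 | (2E)-3-[(7S)-7-hydroxy-4-iodo-7-methyl-6-oxo-7,8-dihydro-6H-isochromen-3-yl]prop-2-en-1-yl acetate | CC(=O)OC/C=C/C1=C(I)C2=CC(=O)[C@@](C)(O)CC2=CO1
F2 | step 9 | 7-hydroxy-2,2,5-trimethyl-4H-1,3-benzodioxin-4-one | Cc1cc(O)cc2OC(C)(C)OC(=O)c12
F3 | step 9 | 7-[(tert-butyldimethylsilyl)oxy]-2,2,5-trimethyl-4H-1,3-benzodioxin-4-one | Cc1cc(O[Si](C)(C)C(C)(C)C)cc2OC(C)(C)OC(=O)c12
F4 | step 9 | (7S)-3-[(1E)-3-acetoxyprop-1-en-1-yl]-7-methyl-6-oxo-7,8-dihydro-6H-isochromen-7-yl 4-[(tert-butyldimethylsilyl)oxy]-2-hydroxy-6-methylbenzoate | CC(=O)OC/C=C/C1=CC2=CC(=O)[C@@](C)(OC(=O)c3c(C)cc(O[Si](C)(C)C(C)(C)C)cc3O)CC2=CO1
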